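The benzene ring is not bought but assembled: the para relation between the hydroxyl-bearing C4 and the chain-bearing C1 of the arene corresponds to a 4-substituted cyclohex-2-enone. That enone is cut at ring bonds C1–C6 and C2–C3 into methyl vinyl ketone and the aldehyde end (CHO and α-carbon) of nonadecyl 5-oxopentanoate, an ester that already carries the complete C19 chain and the future propanoate arm. One amine-catalysed Michael addition–aldol condensation closes the carbocycle with oxygen and side chain locked 1,4, so no arene substitution or phenol protection is needed. Aerobic palladium-catalysed dehydrogenation then aromatises the enone to the target.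

Key step: step 3

Remark: the target has no stereocentre and no stereogenic double bond; the single sp3 ring carbon created in the annulation is left uncontrolled because aromatisation flattens it.

Step 1
Reactants: 1 hex-5-enoic acid; 2 nonadecan-1-ol
Product: 3 nonadecyl hex-5-enoate
Conditions: DCC (1.1 equiv), DMAP (cat.), CH2Cl2, 0 °C to rt
Reagents that add atoms: none
Why: Steglich esterification, in which DCC activates the acid as its O-acylisourea and DMAP relays the acyl group to the unhindered primary alcohol under neutral conditions that leave the terminal alkene untouched.

Step 2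
Reactants: 3 nonadecyl hex-5-enoate
Product: 5 nonadecyl 5-oxopentanoate, via secondary ozonide 4 (not isolated)
Conditions: O3/O2, CH2Cl2, −40 °C; then PPh3, −40 °C to rt
Reagents that add atoms: ozone, [O-][O+]=O
Why: Ozonolysis with reductive work-up, in which ozone adds to the only alkene by 1,3-dipolar cycloaddition, the Criegee fragments recombine to the 1,2,4-trioxolane, and PPh3 reduces it to the aldehyde while the saturated ester is inert and the terminal carbon leaves as formaldehyde.

Step 3
Reactants: 5 nonadecyl 5-oxopentanoate; 6 methyl vinyl ketone (but-3-en-2-one)
Product: 8 nonadecyl 3-(4-oxocyclohex-2-en-1-yl)propanoate (configuration at ring C1 uncontrolled), via keto aldehyde 7 (not isolated)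
Conditions: 6 (1.5 equiv), (S)-2-(methoxydiphenylmethyl)pyrrolidine (10 mol%, either enantiomer serves), ethyl 3,4-dihydroxybenzoate (20 mol%), toluene, 4 °C to rt; evaporate excess 6; then TsOH·H2O (30 mol%), toluene, 80 °C, one pot
Reagents that add atoms: none
Why: The secondary amine condenses with the unhindered aldehyde of 5 to an enamine whose nucleophilic carbon (C4 of the pentanoate, the future ring C1) adds to the terminus of 6, and hydrolysis returns the catalyst and keto aldehyde 7, which now holds ring bond C1–C6. Acid then drives the intramolecular aldol condensation of the methyl-side enol (or enamine) of the ketone onto the aldehyde, a 6-(enolendo)-exo-trig closure, and loss of water leaves ring bond C2–C3 as the conjugated C=C. The closest known chemistry is the organocatalytic Michael addition of unbranched aldehydes to vinyl ketones followed by Robinson-type cyclodehydration to 4-substituted cyclohex-2-enones. Ring C1 becomes a stereocentre that nothing later depends on, so no element is asked to control it and it is erased on aromatisation. The step needs mono-alkylation at the aldehyde α-carbon and closure through the ketone methyl: the bulky amine activates only the aldehyde and cannot readily form the enamine of the α-branched adduct, while closure through the ketone methylene or the ester α-carbon would give four-membered rings, so only the six-membered enone can form. The ester survives because neither hydroxide nor alkoxide is present.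

Step 4
Reactants: 8 nonadecyl 3-(4-oxocyclohex-2-en-1-yl)propanoate
Product: 10 nonadecyl 3-(4-hydroxyphenyl)propanoate (target), via cyclohexadienone 9 (not isolated)
Conditions: Pd(OCOCF3)2 (5 mol%), 2-(dimethylamino)pyridine (10 mol%), TsOH·H2O (20 mol%), O2 (1 atm), DMSO, 80 °C
Reagents that add atoms: none
Why: Aerobic palladium-catalysed dehydrogenation of a cyclohexenone to a phenol, in which a divalent palladium enolate formed at the α′-CH2 (ring C5) undergoes β-hydride elimination from C6 to give cross-conjugated dienone 9, which tautomerises at once to the phenol by moving the C1 hydrogen to oxygen, while O2 reoxidises zerovalent palladium and the ester and alkyl chain are spectators.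

Compound list
1 | hex-5-enoic acid | C=CCCCC(=O)O | starting material
2 | nonadecan-1-ol | CCCCCCCCCCCCCCCCCCCO | starting material
3 | nonadecyl hex-5-enoate | CCCCCCCCCCCCCCCCCCCOC(=O)CCCC=C | intermediate
4 | nonadecyl 4-(1,2,4-trioxolan-3-yl)butanoate (secondary ozonide) | CCCCCCCCCCCCCCCCCCCOC(=O)CCCC1OCOO1 | intermediate (not isolated)
5 | nonadecyl 5-oxopentanoate | CCCCCCCCCCCCCCCCCCCOC(=O)CCCC=O | intermediate
6 | methyl vinyl ketone (but-3-en-2-one) | CC(=O)C=C | starting material
7 | nonadecyl 4-formyl-7-oxooctanoate (keto aldehyde, configuration uncontrolled) | CCCCCCCCCCCCCCCCCCCOC(=O)CCC(C=O)CCC(C)=O | intermediate (not isolated)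
8 | nonadecyl 3-(4-oxocyclohex-2-en-1-yl)propanoate (configuration at ring C1 uncontrolled) | CCCCCCCCCCCCCCCCCCCOC(=O)CCC1C=CC(=O)CC1 | intermediate
9 | nonadecyl 3-(4-oxocyclohexa-2,5-dien-1-yl)propanoate | CCCCCCCCCCCCCCCCCCCOC(=O)CCC1C=CC(=O)C=C1 | intermediate (not isolated)
10 | nonadecyl 3-(4-hydroxyphenyl)propanoate | CCCCCCCCCCCCCCCCCCCOC(=O)CCc1ccc(O)cc1 | target

Total step count: 4
Longest linear sequence: 4 steps (1 and 2 to 10)

Steps most likely to fail

1. Step 3. Self-aldol condensation of the unbranched aldehyde, oligomerisation of the vinyl ketone or N-alkylation of the catalyst may outrun the Michael addition, and the cyclodehydration may stall at the open-chain stage or turn intermolecular. The fallback is a stoichiometric Stork enamine annulation that sets out from 5 and comes back at 8. Compound 5 is condensed with piperidine (1.1 equiv, 4 Å molecular sieves, toluene, rt) to nonadecyl (E)-5-(piperidin-1-yl)pent-4-enoate F1, used crude. Addition of 6 (MeCN, rt then reflux) should give the alkylated enamine nonadecyl 4-(3-oxobutyl)-5-(piperidin-1-yl)pent-4-enoate F2, which may rest as its cyclic aminal. Heating with aqueous AcOH/NaOAc buffer hydrolyses F2 to 7 and condenses it to 8.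

2. Step 4. Palladium may aggregate to inactive metal before conversion is complete, and the waxy ester may dissolve poorly in DMSO, so that dehydrogenation stalls. The fallback replaces metal-catalysed dehydrogenation by halogenation–dehydrohalogenation, sets out from 8 and comes back at 10. CuBr2 (2.2 equiv) and LiBr in MeCN at reflux should brominate the α′-position to nonadecyl 3-(5-bromo-4-oxocyclohex-2-en-1-yl)propanoate F3. F3 loses hydrogen bromide in the hot mixture to give dienone 9, which tautomerises to 10.

3. Step 2. The waxy ester may crystallise at low temperature and be cleaved incompletely, the aldehyde may be over-oxidised to the acid on prolonged ozone exposure, or the ozonide may be reduced incompletely. The fallback adjusts the oxidation state of a glutarate instead of cleaving an alkene, sets out from 2 and comes back at 5. Compound 2 opens glutaric anhydride (O=C1CCCC(=O)O1; DMAP cat., toluene, 90 °C) to 5-(nonadecyloxy)-5-oxopentanoic acid F4. BH3·SMe2 (THF, 0 °C) reduces the free acid chemoselectively to nonadecyl 5-hydroxypentanoate F5. TEMPO (cat.)/PhI(OAc)2 in CH2Cl2 at rt oxidises F5 to 5, which is used promptly so that the hydroxy ester has no time to lactonise.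

Further compounds
F1 | step 3 | nonadecyl (E)-5-(piperidin-1-yl)pent-4-enoate | CCCCCCCCCCCCCCCCCCCOC(=O)CC/C=C/N1CCCCC1
F2 | step 3 | nonadecyl 4-(3-oxobutyl)-5-(piperidin-1-yl)pent-4-enoate (enamine geometry undefined) | CCCCCCCCCCCCCCCCCCCOC(=O)CCC(CCC(C)=O)=CN1CCCCC1
F3 | step 4 | nonadecyl 3-(5-bromo-4-oxocyclohex-2-en-1-yl)propanoate (diastereomer mixture) | CCCCCCCCCCCCCCCCCCCOC(=O)CCC1C=CC(=O)C(Br)C1
F4 | step 2 | 5-(nonadecyloxy)-5-oxopentanoic acid | CCCCCCCCCCCCCCCCCCCOC(=O)CCCC(=O)O
F5 | step 2 | nonadecyl 5-hydroxypentanoate | CCCCCCCCCCCCCCCCCCCOC(=O)CCCCO
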